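**Retrosynthetic overview**

1. Enabling feature: the quaternary C2 of the 2,3,4,7-tetrahydrooxepine carries both the ring oxygen O1 and the carboxyl group, and O1 is bonded on its other side to the allylic methylene C7. With C7 raised to the aldehyde level, O1–C2–C(=O)–O–C7 closes to a 1,3-dioxolan-4-one, so C2 becomes an enolate carbon whose chirality is stored at C7.
2. Key disconnection: C2–CH2(C=O)Ar. The dioxolanone enolate, made from (S)-2-hydroxyhex-5-enoic acid and a 2-substituted acrolein that holds the whole side chain, is alkylated with the phenacyl bromide of 2',5'-bis(silyloxy)acetophenone; C7 hands the chirality back to C2.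
3. Ring order: the temporary dioxolanone first; then the oxepine by ring-closing metathesis (C5=C6) across the dioxolanone to a 7,9-dioxabicyclo[4.2.1]nonenone; then silane opening of the acylal removes the temporary ring and frees O1–C7H2 and CO2H together. Both benzene rings are bought.
4. Side chain: copper-catalysed SN2′ opening of isoprene monoxide sets the E-trisubstituted alkene, Steglich esterification brings in the silylated p-coumarate, and α-methylenation makes the acrolein.
5. End: one fluoride deprotection of three aryl silyl ethers.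

Key step: step 10

Remark: 2-(2-bromoethyl)-1,3-dioxolane, racemic 2-methyl-2-vinyloxirane and (S)-2-aminohex-5-enoic acid are taken as commercial; TBS = tert-butyldimethylsilyl, TMS = trimethylsilyl; the oxepine is numbered O1, C2 (quaternary, R), C3, C4, C5=C6, C7.

**Route**

Step 1
Reactants: 1 2-(2-bromoethyl)-1,3-dioxolane; 2 2-methyl-2-vinyloxirane (racemic)
Product: 4 (E)-6-(1,3-dioxolan-2-yl)-2-methylhex-2-en-1-ol, via Grignard reagent 3 (not isolated)
Conditions: Mg, THF, 25 °C; then 2, CuI (10 mol%), THF, −30 → 0 °C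
Reagents that add atoms: none
Why: Copper-catalysed SN2′ opening of a vinyl epoxide by a Grignard reagent is a standard route to (E)-2-methylalk-2-en-1-ols, so the E-trisubstituted alkene of the side chain should form here together with the acetal-masked aldehyde chain (any Z isomer is removed by chromatography).

Step 2
Reactants: 5 (E)-4-hydroxycinnamic acid (p-coumaric acid)
Product: 7 (E)-3-[4-(TBSO)phenyl]acrylic acid, via bis-silyl derivative 6 (not isolated)
Conditions: TBSCl (2.5 equiv), imidazole, DMF, rt; then AcOH–THF–H2O (3:1:1), rt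
Reagents that add atoms: tert-butyldimethylsilyl chloride, CC(C)(C)[Si](C)(C)Cl
Why: Silylation of phenol and acid followed by selective hydrolysis of the much more labile silyl ester should leave the acid free and the phenol protected as an aryl silyl ether that survives acid but falls to fluoride.

Step 3
Reactants: 4 (E)-6-(1,3-dioxolan-2-yl)-2-methylhex-2-en-1-ol; 7 (E)-3-[4-(TBSO)phenyl]acrylic acid
Product: 8 (E)-6-(1,3-dioxolan-2-yl)-2-methylhex-2-en-1-yl (E)-3-[4-(TBSO)phenyl]acrylate
Conditions: DCC, DMAP (cat.), CH2Cl2, 0 °C → rt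
Reagents that add atoms: none
Why: Steglich esterification of a primary allylic alcohol with a cinnamic acid should proceed without touching the acetal or the aryl silyl ether.

Step 4
Reactants: 8 (E)-6-(1,3-dioxolan-2-yl)-2-methylhex-2-en-1-yl (E)-3-[4-(TBSO)phenyl]acrylate
Product: 9 (E)-2-methyl-7-oxohept-2-en-1-yl (E)-3-[4-(TBSO)phenyl]acrylate
Conditions: TsOH·H2O (10 mol%), THF–H2O (4:1), 40 °C
Reagents that add atoms: water, O
Why: Acid-catalysed acetal hydrolysis should free the aldehyde, since the aryl silyl ether and the allylic ester tolerate dilute acid.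

Step 5
Reactants: 9 (E)-2-methyl-7-oxohept-2-en-1-yl (E)-3-[4-(TBSO)phenyl]acrylate
Product: 10 (E)-6-formyl-2-methylhepta-2,6-dien-1-yl (E)-3-[4-(TBSO)phenyl]acrylate
Conditions: 37% aq. CH2O, pyrrolidine (10 mol%), propionic acid (10 mol%), i-PrOH, 45 °C
Reagents that add atoms: formaldehyde, C=O
Why: Amine/acid-catalysed α-methylenation with formaldehyde (Mannich condensation then elimination) should turn the unbranched aldehyde into the 2-substituted acrolein, which holds the future C7 at the aldehyde level and the methylene needed for the later metathesis.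

Step 6
Reactants: 11 (S)-2-aminohex-5-enoic acid
Product: 12 (S)-2-hydroxyhex-5-enoic acid
Conditions: NaNO2, 1 M H2SO4, 0 °C → rt
Reagents that add atoms: water, O
Why: Diazotisation of an α-amino acid in aqueous acid proceeds with net retention by way of the α-lactone (double inversion), so the (S) configuration should be carried over to the hydroxy acid and the terminal alkene is not affected.

Step 7
Reactants: 12 (S)-2-hydroxyhex-5-enoic acid; 10 (E)-6-formyl-2-methylhepta-2,6-dien-1-yl (E)-3-[4-(TBSO)phenyl]acrylate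
Product: 14 (2S,5S)-5-(but-3-en-1-yl)-2-{(5E)-6-methyl-7-[(E)-3-(4-TBSO-phenyl)acryloyloxy]hepta-1,5-dien-2-yl}-1,3-dioxolan-4-one (2,5-cis), via bis-trimethylsilyl derivative 13 (not isolated)
Conditions: TMSCl, Et3N, CH2Cl2, 0 °C → rt, filtered under argon; then 10, TMSOTf (10 mol%), CH2Cl2, −78 °C
Reagents that add atoms: none
Why: Silyl-triflate-catalysed acetalisation of the bis-silylated α-hydroxy acid with the aldehyde is kinetically cis-selective at low temperature, so the C5 stereocentre should set the new acetal centre as (2S) with both substituents on the same face, and any trans isomer is removed by chromatography.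

Step 8
Reactants: 15 1-(2,5-dihydroxyphenyl)ethan-1-one
Product: 16 1-[2,5-bis(TBSO)phenyl]ethan-1-one
Conditions: TBSCl (2.5 equiv), imidazole, DMAP (cat.), DMF, 50 °C
Reagents that add atoms: tert-butyldimethylsilyl chloride, CC(C)(C)[Si](C)(C)Cl
Why: Silylation with TBSCl/imidazole should cap both phenols (the hydrogen-bonded 2-hydroxyl needs gentle heating), which removes the acidic protons before enolate chemistry.

Step 9
Reactants: 16 1-[2,5-bis(TBSO)phenyl]ethan-1-one
Product: 18 2-bromo-1-[2,5-bis(TBSO)phenyl]ethan-1-one, via trimethylsilyl enol ether 17 (not isolated)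
Conditions: LiHMDS, TMSCl, THF, −78 → 0 °C; then NBS, THF, −78 → 0 °C
Reagents that add atoms: N-bromosuccinimide, O=C1CCC(=O)N1Br
Why: Trapping the kinetic enolate as its silyl enol ether and brominating it with NBS is a regiospecific α-bromination that should avoid bromination of the electron-rich ring.

Step 10
Reactants: 14 (2S,5S)-cis-dioxolanone; 18 2-bromo-1-[2,5-bis(TBSO)phenyl]ethan-1-one
Product: 20 (2S,5R)-5-(but-3-en-1-yl)-5-{2-[2,5-bis(TBSO)phenyl]-2-oxoethyl}-2-{(5E)-6-methyl-7-[(E)-3-(4-TBSO-phenyl)acryloyloxy]hepta-1,5-dien-2-yl}-1,3-dioxolan-4-one (butenyl cis to the C2 substituent), via lithium enolate 19 (not isolated)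
Conditions: LiHMDS (1.0 equiv), THF, −78 °C; then 18, THF–DMPU, −78 → −50 °C
Reagents that add atoms: none
Why: LiHMDS removes the only α-proton of 14 to give the planar lithium enolate 19, in which the C5 stereocentre is erased and its information is held by the acetal carbon (the future C7); SN2 attack of this enolate on the highly SN2-active phenacyl bromide 18 forms the C–CH2 bond. The closest known reaction type is the self-regeneration of stereocentres, that is, alkylation of 2-substituted 1,3-dioxolan-4-one enolates to quaternary α-alkoxy acid derivatives. No ring is closed in this step; it joins the two halves, so that every carbon of the target is in place afterwards. The new quaternary centre (5R, the future C2 with R configuration) is controlled by the acetal stereocentre: its alkenyl group shields one face of the enolate and the electrophile enters trans to it, which is net retention at C5 and leaves the butenyl chain cis to the alkenyl group. The step needs face selectivity and C-alkylation by substitution instead of proton transfer or carbonyl addition; the first is secured by the 2,5-cis pattern set in step 7 and checked by step 11, the second by the low temperature, the soft lactone enolate and exactly one equivalent of base.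

Step 11
Reactants: 20 (2S,5R)-alkylated dioxolanone
Product: 21 (1R,6S)-1-{2-[2,5-bis(TBSO)phenyl]-2-oxoethyl}-5-{(3E)-4-methyl-5-[(E)-3-(4-TBSO-phenyl)acryloyloxy]pent-3-en-1-yl}-7,9-dioxabicyclo[4.2.1]non-4-en-8-one
Conditions: Grubbs second-generation catalyst (5 mol%), CH2Cl2 (2 mM), 40 °C
Reagents that add atoms: none
Why: Ring-closing metathesis between the terminal alkene and the 1,1-disubstituted alkene, which the dioxolanone holds cis on a five-membered ring, should close the seven-membered ring as a bridged bicyclo[4.2.1]nonene with the trisubstituted C5=C6 alkene, while any epimer alkylated on the wrong face cannot reach this ring and is left behind.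

Step 12
Reactants: 21 (1R,6S)-bicyclic acylal
Product: 23 (R)-2-{2-[2,5-bis(TBSO)phenyl]-2-oxoethyl}-6-{(3E)-4-methyl-5-[(E)-3-(4-TBSO-phenyl)acryloyloxy]pent-3-en-1-yl}-2,3,4,7-tetrahydrooxepine-2-carboxylic acid, via triethylsilyl ester 22 (not isolated)
Conditions: Et3SiH (3 equiv), TMSOTf (20 mol%), CH2Cl2, −78 → −40 °C; then pH 7 buffer
Reagents that add atoms: none
Why: Silyl triflate ionises the acylal at its acyloxy C–O bond to an oxocarbenium ion stabilised by the ring oxygen and the alkene, which triethylsilane reduces at C7 (ionic hydrogenation, known for 1,3-dioxolan-4-ones as a route to α-alkoxy acids), so the temporary ring should be converted into the O1–C7H2 ether and the free acid in one operation while the hindered aryl ketone survives at low temperature.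

Step 13
Reactants: 23 tris-TBS acid
Product: 24 (R)-2-[2-(2,5-dihydroxyphenyl)-2-oxoethyl]-6-{(3E)-5-[(E)-3-(4-hydroxyphenyl)acryloyloxy]-4-methylpent-3-en-1-yl}-2,3,4,7-tetrahydrooxepine-2-carboxylic acid
Conditions: TBAF (3.5 equiv), AcOH (4 equiv), THF, 0 °C → rt
Reagents that add atoms: none
Why: Fluoride buffered with acetic acid should cleave the three aryl silyl ethers without base-induced β-elimination of the ring oxygen from the β-alkoxy ketone or cleavage of the coumarate ester.

**Compound list**

1 | 2-(2-bromoethyl)-1,3-dioxolane | BrCCC1OCCO1 | starting material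
2 | 2-methyl-2-vinyloxirane (racemic) | C=CC1(C)CO1 | starting material
3 | [2-(1,3-dioxolan-2-yl)ethyl]magnesium bromide | Br[Mg]CCC1OCCO1 | intermediate
4 | (E)-6-(1,3-dioxolan-2-yl)-2-methylhex-2-en-1-ol | C/C(=C\CCCC1OCCO1)CO | intermediate
5 | (E)-4-hydroxycinnamic acid | OC(=O)/C=C/c1ccc(O)cc1 | starting material
6 | tert-butyldimethylsilyl (E)-3-[4-(TBSO)phenyl]acrylate | CC(C)(C)[Si](C)(C)OC(=O)/C=C/c1ccc(O[Si](C)(C)C(C)(C)C)cc1 | intermediate
7 | (E)-3-[4-(TBSO)phenyl]acrylic acid | OC(=O)/C=C/c1ccc(O[Si](C)(C)C(C)(C)C)cc1 | intermediate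
8 | (E)-6-(1,3-dioxolan-2-yl)-2-methylhex-2-en-1-yl (E)-3-[4-(TBSO)phenyl]acrylate | C/C(=C\CCCC1OCCO1)COC(=O)/C=C/c1ccc(O[Si](C)(C)C(C)(C)C)cc1 | intermediate
9 | (E)-2-methyl-7-oxohept-2-en-1-yl (E)-3-[4-(TBSO)phenyl]acrylate | C/C(=C\CCCC=O)COC(=O)/C=C/c1ccc(O[Si](C)(C)C(C)(C)C)cc1 | intermediate
10 | (E)-6-formyl-2-methylhepta-2,6-dien-1-yl (E)-3-[4-(TBSO)phenyl]acrylate | C/C(=C\CCC(=C)C=O)COC(=O)/C=C/c1ccc(O[Si](C)(C)C(C)(C)C)cc1 | intermediate
11 | (S)-2-aminohex-5-enoic acid | C=CCC[C@H](N)C(=O)O | starting material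
12 | (S)-2-hydroxyhex-5-enoic acid | C=CCC[C@H](O)C(=O)O | intermediate
13 | trimethylsilyl (S)-2-(trimethylsilyloxy)hex-5-enoate | C=CCC[C@H](O[Si](C)(C)C)C(=O)O[Si](C)(C)C | intermediate
14 | (2S,5S)-5-(but-3-en-1-yl)-2-{(5E)-6-methyl-7-[(E)-3-(4-TBSO-phenyl)acryloyloxy]hepta-1,5-dien-2-yl}-1,3-dioxolan-4-one | C=CCC[C@H]1C(=O)O[C@@H](C(=C)CC/C=C(\C)COC(=O)/C=C/c2ccc(O[Si](C)(C)C(C)(C)C)cc2)O1 | intermediate
15 | 1-(2,5-dihydroxyphenyl)ethan-1-one | CC(=O)c1cc(O)ccc1O | starting material
16 | 1-[2,5-bis(TBSO)phenyl]ethan-1-one | CC(=O)c1cc(O[Si](C)(C)C(C)(C)C)ccc1O[Si](C)(C)C(C)(C)C | intermediate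
17 | {1-[2,5-bis(TBSO)phenyl]vinyloxy}trimethylsilane | C=C(O[Si](C)(C)C)c1cc(O[Si](C)(C)C(C)(C)C)ccc1O[Si](C)(C)C(C)(C)C | intermediate
18 | 2-bromo-1-[2,5-bis(TBSO)phenyl]ethan-1-one | O=C(CBr)c1cc(O[Si](C)(C)C(C)(C)C)ccc1O[Si](C)(C)C(C)(C)C | intermediate
19 | lithium enolate of 14 (acetal carbon 2S) | C=CCC1=C([O-])O[C@@H](C(=C)CC/C=C(\C)COC(=O)/C=C/c2ccc(O[Si](C)(C)C(C)(C)C)cc2)O1.[Li+] | intermediate
20 | (2S,5R)-5-(but-3-en-1-yl)-5-{2-[2,5-bis(TBSO)phenyl]-2-oxoethyl}-2-{(5E)-6-methyl-7-[(E)-3-(4-TBSO-phenyl)acryloyloxy]hepta-1,5-dien-2-yl}-1,3-dioxolan-4-one | C=CCC[C@@]1(CC(=O)c2cc(O[Si](C)(C)C(C)(C)C)ccc2O[Si](C)(C)C(C)(C)C)C(=O)O[C@@H](C(=C)CC/C=C(\C)COC(=O)/C=C/c2ccc(O[Si](C)(C)C(C)(C)C)cc2)O1 | intermediate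
21 | (1R,6S)-1-{2-[2,5-bis(TBSO)phenyl]-2-oxoethyl}-5-{(3E)-4-methyl-5-[(E)-3-(4-TBSO-phenyl)acryloyloxy]pent-3-en-1-yl}-7,9-dioxabicyclo[4.2.1]non-4-en-8-one | C/C(=C\CCC1=CCC[C@]2(CC(=O)c3cc(O[Si](C)(C)C(C)(C)C)ccc3O[Si](C)(C)C(C)(C)C)O[C@H]1OC2=O)COC(=O)/C=C/c1ccc(O[Si](C)(C)C(C)(C)C)cc1 | intermediate
22 | triethylsilyl ester of 23 | C/C(=C\CCC1=CCC[C@@](CC(=O)c2cc(O[Si](C)(C)C(C)(C)C)ccc2O[Si](C)(C)C(C)(C)C)(C(=O)O[Si](CC)(CC)CC)OC1)COC(=O)/C=C/c1ccc(O[Si](C)(C)C(C)(C)C)cc1 | intermediate
23 | (R)-2-{2-[2,5-bis(TBSO)phenyl]-2-oxoethyl}-6-{(3E)-4-methyl-5-[(E)-3-(4-TBSO-phenyl)acryloyloxy]pent-3-en-1-yl}-2,3,4,7-tetrahydrooxepine-2-carboxylic acid | C/C(=C\CCC1=CCC[C@@](CC(=O)c2cc(O[Si](C)(C)C(C)(C)C)ccc2O[Si](C)(C)C(C)(C)C)(C(=O)O)OC1)COC(=O)/C=C/c1ccc(O[Si](C)(C)C(C)(C)C)cc1 | intermediate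
24 | (R)-2-[2-(2,5-dihydroxyphenyl)-2-oxoethyl]-6-{(3E)-5-[(E)-3-(4-hydroxyphenyl)acryloyloxy]-4-methylpent-3-en-1-yl}-2,3,4,7-tetrahydrooxepine-2-carboxylic acid | C/C(=C\CCC1=CCC[C@@](CC(=O)c2cc(O)ccc2O)(C(=O)O)OC1)COC(=O)/C=C/c1ccc(O)cc1 | target

**Step count and risks**

Total step count: 13. Longest linear sequence: 9 steps (1, 3, 4, 5, 7, 10, 11, 12, 13).

Step 10 (key alkylation). What may go wrong: weak face discrimination, because the trigonal acetal substituent shields the enolate less than a tert-butyl group would, and quenching of the enolate by proton transfer from the acidic α-bromoketone or by its attack on the ketone carbonyl. Fallback (same bond, reversed polarity, catalyst control): setting out from 16, the enol ether 17 is isolated and added to allyl 2-oxohex-5-enoate F1 (one step from diallyl oxalate and but-3-en-1-ylmagnesium bromide) in a copper(II)–bis(oxazoline)-catalysed Mukaiyama aldol addition [Cu(OTf)2, (R,R)-tert-butyl-bis(oxazoline), THF, −78 °C, then dilute acid]. Chelation of the 1,2-dicarbonyl unit to copper should expose one ketone face and give the tertiary aldol allyl (R)-2-{2-[2,5-bis(TBSO)phenyl]-2-oxoethyl}-2-hydroxyhex-5-enoate F2. Pd(PPh3)4/morpholine removes the allyl ester without base, so no retro-aldol is expected, and gives the hydroxy acid F3. TMSOTf/Et3N gives its bis-trimethylsilyl derivative F4, which is condensed with 10 as in step 7 to give 20 together with its acetal epimer F5, which is separated and re-equilibrated with TMSOTf. The route is rejoined at 20.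

Step 7 (dioxolanone formation). What may go wrong: incomplete cis control with a trigonal α-carbon, or conjugate addition and oligomerisation of the acrolein under the Lewis acid. Fallback (the enal is masked): setting out from 10, conjugate addition of benzeneselenol (PhSeSePh, NaBH4, EtOH) gives the saturated α-branched aldehyde (E)-6-formyl-2-methyl-7-(phenylselanyl)hept-2-en-1-yl (E)-3-[4-(TBSO)phenyl]acrylate F6. α-Branched saturated aldehydes are the best partners for the cis-selective condensation with 13, which should give the selenide dioxolanone F7. Oxidation (NaIO4) and selenoxide syn-elimination, which can only involve the hydrogen on the future C6, restores the 1,1-disubstituted alkene and returns to the route at 14.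

Step 12 (reductive opening). What may go wrong: over-reduction of the aryl ketone, hydride delivery to C5 instead of C7, or capture of the oxocarbenium ion by the side-chain alkene. Fallback (π-allylpalladium chemistry in place of the oxocarbenium ion, ring closed afterwards): setting out from 20, the allylic acylal is ionised by Pd(0)/PBu3 and the 1-alkoxy-π-allyl complex is reduced with ammonium formate. This is the formate hydrogenolysis of allylic esters, in which hydride goes to the more substituted, oxygen-bearing terminus; the acylal should ionise more readily than the trisubstituted allylic coumarate. The product is the diene ether acid F8, and ring-closing metathesis of F8 (Grubbs second-generation catalyst) closes the oxepine directly and rejoins the route at 23.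

Further compounds
F1 | step 10 | allyl 2-oxohex-5-enoate | C=CCCC(=O)C(=O)OCC=C
F2 | step 10 | allyl (R)-2-{2-[2,5-bis(TBSO)phenyl]-2-oxoethyl}-2-hydroxyhex-5-enoate | C=CCC[C@@](O)(CC(=O)c1cc(O[Si](C)(C)C(C)(C)C)ccc1O[Si](C)(C)C(C)(C)C)C(=O)OCC=C
F3 | step 10 | (R)-2-{2-[2,5-bis(TBSO)phenyl]-2-oxoethyl}-2-hydroxyhex-5-enoic acid | C=CCC[C@@](O)(CC(=O)c1cc(O[Si](C)(C)C(C)(C)C)ccc1O[Si](C)(C)C(C)(C)C)C(=O)O
F4 | step 10 | trimethylsilyl (R)-2-{2-[2,5-bis(TBSO)phenyl]-2-oxoethyl}-2-(trimethylsilyloxy)hex-5-enoate | C=CCC[C@@](O[Si](C)(C)C)(CC(=O)c1cc(O[Si](C)(C)C(C)(C)C)ccc1O[Si](C)(C)C(C)(C)C)C(=O)O[Si](C)(C)C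
F5 | step 10 | (2R,5R)-acetal epimer of 20 | C=CCC[C@@]1(CC(=O)c2cc(O[Si](C)(C)C(C)(C)C)ccc2O[Si](C)(C)C(C)(C)C)C(=O)O[C@H](C(=C)CC/C=C(\C)COC(=O)/C=C/c2ccc(O[Si](C)(C)C(C)(C)C)cc2)O1
F6 | step 7 | (E)-6-formyl-2-methyl-7-(phenylselanyl)hept-2-en-1-yl (E)-3-[4-(TBSO)phenyl]acrylate (both epimers at C6) | C/C(=C\CCC(C[Se]c1ccccc1)C=O)COC(=O)/C=C/c1ccc(O[Si](C)(C)C(C)(C)C)cc1
F7 | step 7 | (2S,5S)-5-(but-3-en-1-yl)-2-{(5E)-6-methyl-1-(phenylselanyl)-7-[(E)-3-(4-TBSO-phenyl)acryloyloxy]hept-5-en-2-yl}-1,3-dioxolan-4-one (both side-chain epimers) | C=CCC[C@H]1C(=O)O[C@@H](C(C[Se]c2ccccc2)CC/C=C(\C)COC(=O)/C=C/c2ccc(O[Si](C)(C)C(C)(C)C)cc2)O1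
F8 | step 12 | (R)-2-{2-[2,5-bis(TBSO)phenyl]-2-oxoethyl}-2-({(5E)-6-methyl-2-methylidene-7-[(E)-3-(4-TBSO-phenyl)acryloyloxy]hept-5-en-1-yl}oxy)hex-5-enoic acid | C=CCC[C@@](CC(=O)c1cc(O[Si](C)(C)C(C)(C)C)ccc1O[Si](C)(C)C(C)(C)C)(C(=O)O)OCC(=C)CC/C=C(\C)COC(=O)/C=C/c1ccc(O[Si](C)(C)C(C)(C)C)cc1
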